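## Analysis of the target

- The target is a flavonol, 8-(1,1-dimethylallyl)kaempferol. Benzene ring A is fused to pyranone ring C, with hydroxyl groups on C3, C5 and C7, a 4-hydroxyphenyl ring B on C2, and a 2-methylbut-3-en-2-yl group bonded through its quaternary carbon to C8.
- There is no stereocenter, so every selectivity question is one of position. The quaternary carbon has to sit on C8 (between O1 and O7) and not on C6, and the two ortho oxygens of ring A must be told apart, one becoming O1 and the other the chelated 5-OH.
- The tert-allyl group is the sensitive part. Next to the free 7-OH it can close to a dihydrofuran under strong acid, it rearranges further on prolonged heating, and its vinyl group forbids hydrogenolysis. This rules out benzyl ethers and Lewis-acid demethylation and points to acetal protection that dilute acid removes.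
- The four acidic hydroxyl groups on an electron-rich skeleton make the free polyphenol easy to oxidize, so it is unveiled only at the end.
- The hard problems are two. The crowded aryl–C(quaternary) bond is delivered by a sigmatropic route only if the allyl group stops at the right ortho carbon. The 3-oxygenated pyranone has to be built without oxidants that attack the alkene.
- The strategy rests on ring B. It is joined to C2 through C1' and carries nothing but the 4'-OH. C2', C3', C4' (with its oxygen) and C5' map onto a 1-methoxy-3-silyloxybutadiene, and C1' and C6' onto an ethynyl group on C2. Ring B can therefore be grown on a finished chromone by cycloaddition and aromatization.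

## Retrosynthetic reasoning

**21 to 20.** The last disconnection cuts three O–CH2OMe bonds. Methoxymethyl ethers are chosen because they leave under dilute protic acid, need neither hydrogenation nor a strong Lewis acid, and tolerate the amide base, the palladium coupling and the heating that come before. The 4'-OH needs no protection because it is created in the preceding step.

**20 to 16 and 17.** Ring B is cut at C1'–C2' and C5'–C6'. The cut is made here because ring B is bare apart from its para oxygen, the substitution pattern that diene 17 imprints on an alkyne. This leaves alkyne 16, in which rings A and C are complete, so the largest structural change is made last and convergently. The forward reaction must join the CH2 terminus of 17 to the terminal alkyne carbon and the methoxy-bearing terminus to the carbon on C2, then aromatize by elimination of the methoxy group and hydrolysis of the silyl ether.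

**16 to 11.** The C2–C(sp) bond is cut. Alkyne 16 comes from silylalkyne 15, made by Sonogashira coupling of iodide 13 with 14. Iodide 13 comes from chromone 11 by deprotonation at C2 (through 12) and iodination. C2–H is the most acidic C–H of 11, flanked by O1 and the C3 alkoxy group. Passing through 13 also keeps a conventional aryl cross-coupling in reserve.

**11 to 9.** Ring C is cut at O1–C2 and C2–C3. C2 is a single carbon inserted between the free ortho hydroxyl and the α-methylene of ketone 9, through enaminone 10. Because the C3 oxygen is already on the ketone, the pyranone never has to be oxidized in the presence of the vinyl group.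

**9 to 5.** The α C–O bond of the ketone is cut. Ketone 9 comes from α-hydroxy ketone 8 by acetal protection of the primary alcohol and the 4-OH, and 8 comes from methyl ketone 5 by Rubottom oxidation through 6 and 7. The hydroxyl that stays free in 9 is the one hydrogen-bonded to the carbonyl and flanked by the tert-alkyl group, which is the one that must become O1.

**5 to 4.** The bond between ring A and the quaternary carbon is cut by a retro-Claisen step to prenyl ether 4. The ether sits on the para oxygen (the future O7), not on the chelated ortho oxygen. With the prenyl group on the ortho oxygen, the para carbon would be open and a Cope shift would relay the allyl group there, ending as a normal prenyl group on the future C6. With the ether on O7 the para carbon carries the acetyl group, so the allyl group must stop at an ortho carbon with its 1,1-dimethylallyl connectivity. The hydrogen-bonded 2-OH steers it to C3, the future C8.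

**4 to 1 and 2.** Ether 4 comes from diol 3 by mono-protection of one of two equivalent ortho hydroxyl groups. Diol 3 comes from 1 and 2 by O-alkylation of the most acidic, non-chelated 4-OH.

## Alternatives that were turned down

**Alternative 1:** The reverse prenyl group is assembled on the acetyl carbon by forming both the C–CH3 and C–vinyl bonds of the quaternary carbon.
- Forward key step: the aryl carbonate A1 (tert-butyl carbonate of the ortho-hydroxy acetophenone) is treated with CH3MgBr and then CH2=CHMgBr. The first reagent adds to the ketone, the carbonate moves to the new alkoxide and leaves, and the ortho-quinone methide A2 accepts the vinyl group at its isopropylidene carbon to give phenol A3.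
- For it: the quaternary carbon sits exactly where the acetyl group was, so no sigmatropic direction is in question, and the step is one flask on a two-step precursor. On positional certainty of the side chain it is stronger than the chosen route.
- Against it: A2 has six hydrogens that can shift to oxygen, giving an ortho-isopropenyl phenol, and the vinyl nucleophile must attack a fully substituted carbon. The acetyl carbon is also consumed, so A3 has no C4. An acyl group would have to be put back at one of two open ring positions (only the one between OH and an acetal is wanted), and C3–O, ring C and ring B would all remain to be built.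
- Comparison: the chosen route keeps the acetyl group as C4 and C3, builds the side chain by a rearrangement with a symmetric fallback, and adds ring B to a finished chromone.

**Alternative 2:** Ring A itself is built, with C5–C6, C6–C7, C8–C8a and C8a–C4a formed in one benzannulation.
- Forward key step: irradiation of diazoketone A4 triggers a Wolff rearrangement. The resulting ketene adds siloxyalkyne A5 (which already carries the quaternary carbon) by [2+2], and four-electron ring opening and six-electron closure give benzoate A6.
- For it: every ring A substituent is placed by connectivity, and the three oxygens emerge differentiated (free OH, OMe, silyl ether). On regiocontrol of ring A it is stronger than the chosen route.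
- Against it: it spends a photochemical step and two multi-step fragments (a light- and acid-sensitive diazoketone, and an ynol silyl ether with a neopentyl-type carbon) on a ring that is bought as 1. A6 has a methyl ether on the future O5 whose removal needs a Lewis acid beside the tert-allyl group. Its ester still has to become the α-oxygenated ketone before rings C and B can be made.
- Comparison: the chosen route reaches the same ring A pattern from 1 in three steps and reserves its one uncertain step for ring B.

**Alternative 3:** Ring C is closed at C3–C4 at the flavan-3,4-diol oxidation level.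
- Forward key step: SmI2 (divalent samarium) reduces the aryl aldehyde of dialdehyde A7 to a ketyl that adds to the tethered aliphatic aldehyde, giving diol A8.
- For it: pinacol closure of a six-membered ring is dependable, the C3 oxygen is built in, and ring B enters as a simple arylacetic unit. Its key step is more secure than the chosen cycloaddition.
- Against it:
  - A8 carries three stereocenters the target lacks and sits four electrons below it. The alcohol oxidation and C2–C3 dehydrogenation must be done on an electron-rich system bearing the alkene.
  - A7 needs O-alkylation of the most hindered phenol (between the tert-alkyl and formyl groups) by a secondary benzylic electrophile.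
  - The α-aryloxy aldehyde in A7 can enolize and lose phenoxide. If it is reduced by SmI2 instead of the aryl aldehyde, it would cleave its α C–O bond.
- Comparison: the chosen route keeps ring C at its final oxidation level from the moment it closes and needs no redox corrections.

Key step: step 10

Remark on the chemistry: 18 forms as a racemate and loses its only stereocenter in the same flask. The geometry of enaminone 10 is not controlled and does not matter for ring closure. No other compound on the route needs a stereodescriptor except the (E) geometry of 17.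

## Route

Step 1
Reactants: 1 2,4,6-trihydroxyacetophenone; 2 1-bromo-3-methylbut-2-ene
Product: 3 1-[2,6-dihydroxy-4-(3-methylbut-2-enyloxy)phenyl]ethanone
Conditions: K2CO3 (1.1 equiv), acetone, rt to 40 °C
Reagents that add atoms: none
Why: Williamson O-alkylation; the 4-OH is the most acidic hydroxyl (para to the acetyl group) and the only one not hydrogen-bonded to the carbonyl, so one equivalent of the allylic bromide with a weak base should alkylate it first.

Step 2
Reactants: 3 1-[2,6-dihydroxy-4-(3-methylbut-2-enyloxy)phenyl]ethanone
Product: 4 1-[2-hydroxy-6-(methoxymethoxy)-4-(3-methylbut-2-enyloxy)phenyl]ethanone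
Conditions: MOMCl (1.1 equiv), i-Pr2NEt, CH2Cl2, 0 °C
Reagents that add atoms: chloromethyl methyl ether, COCCl
Why: Acetal protection of a phenol; the two ortho hydroxyl groups are equivalent, and once one is protected the other is locked in the hydrogen bond to the carbonyl and should resist a second alkylation under amine base.

Step 3
Reactants: 4 1-[2-hydroxy-6-(methoxymethoxy)-4-(3-methylbut-2-enyloxy)phenyl]ethanone
Product: 5 1-[2,4-dihydroxy-6-(methoxymethoxy)-3-(2-methylbut-3-en-2-yl)phenyl]ethanone
Conditions: N,N-diethylaniline, 190 °C, sealed tube, Ar
Reagents that add atoms: none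
Why: Aromatic Claisen rearrangement; the [3,3] shift inverts the allyl unit to a C-bound 2-methylbut-3-en-2-yl group on an ortho carbon, and the acetyl-blocked para carbon prevents a Cope relay from ending as a normal prenyl group. The hydrogen-bonded chelate of 2-OH and the carbonyl favours the bond arrangement with C3=C4 double-bond character, which directs the shift to C3 as known for 2-hydroxy-4-allyloxy aryl ketones; the basic solvent buffers the new phenol against ring closure onto the vinyl group.

Step 4
Reactants: 5 1-[2,4-dihydroxy-6-(methoxymethoxy)-3-(2-methylbut-3-en-2-yl)phenyl]ethanone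
Product: 8 2-hydroxy-1-[2,4-dihydroxy-6-(methoxymethoxy)-3-(2-methylbut-3-en-2-yl)phenyl]ethanone, via tris-silyl enol ether 6 (not isolated), via alpha-silyloxy ketone 7 (not isolated)
Conditions: LiN(SiMe3)2 (3.5 equiv), Me3SiCl (4.5 equiv), THF, −78 to 0 °C; mCPBA (1.05 equiv), NaHCO3, CH2Cl2, −20 °C; citric acid, MeOH, rt
Reagents that add atoms: meta-chloroperoxybenzoic acid (mCPBA), O=C(OO)c1cccc(Cl)c1
Why: Rubottom oxidation; in-situ silylation turns both phenols into aryl silyl ethers and the methyl ketone into silyl enol ether 6, which the peracid should epoxidize far faster than the hindered monosubstituted vinyl group. Silyl migration gives 7, and mild acidic methanolysis frees the primary alcohol and both phenols without touching the methoxymethyl ether.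

Step 5
Reactants: 8 2-hydroxy-1-[2,4-dihydroxy-6-(methoxymethoxy)-3-(2-methylbut-3-en-2-yl)phenyl]ethanone
Product: 9 1-[2-hydroxy-4,6-bis(methoxymethoxy)-3-(2-methylbut-3-en-2-yl)phenyl]-2-(methoxymethoxy)ethanone
Conditions: MOMCl (2.4 equiv), i-Pr2NEt, CH2Cl2, 0 °C to rt
Reagents that add atoms: chloromethyl methyl ether, COCCl
Why: Acetal protection; the primary alcohol and the 4-OH should react, while the 2-OH, hydrogen-bonded to the carbonyl and wedged between the tert-alkyl and acyl groups, stays free, as in the usual partial protection of ortho-hydroxyaryl ketones.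

Step 6
Reactants: 9 1-[2-hydroxy-4,6-bis(methoxymethoxy)-3-(2-methylbut-3-en-2-yl)phenyl]-2-(methoxymethoxy)ethanone
Product: 11 3,5,7-tris(methoxymethoxy)-8-(2-methylbut-3-en-2-yl)chromen-4-one, via enaminone 10 (not isolated)
Conditions: Me2NCH(OMe)2 (3 equiv), PhMe, 95 °C; then AcOH, 60 °C
Reagents that add atoms: N,N-dimethylformamide dimethyl acetal, COC(OC)N(C)C
Why: Enaminone chromone synthesis; the formamide acetal condenses at the CH2 between carbonyl and alkoxy group to give 10, then the free 2-OH adds to the enamine carbon (6-endo-trig) and dimethylamine is expelled. Ring C closes with the C3 oxygen already in place, as known for ortho-hydroxyaryl ketones with an α-alkoxy or α-aryl substituent.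

Step 7
Reactants: 11 3,5,7-tris(methoxymethoxy)-8-(2-methylbut-3-en-2-yl)chromen-4-one
Product: 13 2-iodo-3,5,7-tris(methoxymethoxy)-8-(2-methylbut-3-en-2-yl)chromen-4-one, via 2-lithiochromone 12 (not isolated)
Conditions: LiN(i-Pr)2 (1.3 equiv), THF, −78 °C; I2 (1.5 equiv), −78 to −40 °C
Reagents that add atoms: iodine, II
Why: Directed vinylic lithiation and iodination; C2–H, flanked by O1 and the lithium-coordinating C3 methoxymethoxy group, is the most acidic C–H and should be removed by the hindered amide at −78 °C. The aryl C6–H between two alkoxy groups is not deprotonated by an amide base at this temperature.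

Step 8
Reactants: 13 2-iodo-3,5,7-tris(methoxymethoxy)-8-(2-methylbut-3-en-2-yl)chromen-4-one; 14 trimethylsilylacetylene
Product: 15 3,5,7-tris(methoxymethoxy)-8-(2-methylbut-3-en-2-yl)-2-[(trimethylsilyl)ethynyl]chromen-4-one
Conditions: PdCl2(PPh3)2 (3 mol%), CuI (5 mol%), Et3N, THF, rt
Reagents that add atoms: none
Why: Sonogashira coupling; the 2-iodochromone is a vinylogous acyl iodide that should add oxidatively to zerovalent palladium at room temperature, and the copper acetylide of 14 delivers the alkynyl group. The vinyl group and the acetals are inert.

Step 9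
Reactants: 15 3,5,7-tris(methoxymethoxy)-8-(2-methylbut-3-en-2-yl)-2-[(trimethylsilyl)ethynyl]chromen-4-one
Product: 16 2-ethynyl-3,5,7-tris(methoxymethoxy)-8-(2-methylbut-3-en-2-yl)chromen-4-one
Conditions: Bu4NF (1.1 equiv), AcOH (1.2 equiv), THF, −20 to 0 °C
Reagents that add atoms: none
Why: Fluoride-induced cleavage of the alkynyl C–Si bond; acetic acid buffering and low temperature should keep the electrophilic terminal alkyne from adding nucleophiles or oligomerizing. Aryl methoxymethyl ethers are stable to fluoride.

Step 10
Reactants: 16 2-ethynyl-3,5,7-tris(methoxymethoxy)-8-(2-methylbut-3-en-2-yl)chromen-4-one; 17 (E)-1-methoxy-3-(trimethylsilyloxy)buta-1,3-diene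
Product: 20 2-(4-hydroxyphenyl)-3,5,7-tris(methoxymethoxy)-8-(2-methylbut-3-en-2-yl)chromen-4-one, via cyclohexadiene cycloadduct 18 (not isolated), via aryl silyl ether 19 (not isolated)
Conditions: 17 (3 equiv), PhMe, 120 °C, sealed tube; then 0.1 M HCl, THF, 0 °C
Reagents that add atoms: none
Why: Proposed new method: the closest known reaction type is the Diels–Alder addition of 1-methoxy-3-silyloxybutadienes to acetylenic esters and ketones, followed by loss of methanol to 4-hydroxyaryl products; here the alkyne is activated only vinylogously, through C2=C3 to the C4 carbonyl, which has not been shown. The terminal alkyne carbon is the remote electrophilic end of that acceptor system, so the nucleophilic CH2 terminus of 17 should bond there (C5'–C6') and the methoxy-bearing terminus to the carbon on C2 (C1'–C2'). Ring B closes as a six-membered ring in one asynchronous [4+2] cycloaddition that forms both bonds, giving cyclohexa-1,4-diene 18. 1,4-Elimination of methanol across the CH(OMe) and CH2 positions aromatizes 18 to aryl silyl ether 19, and the cold dilute acid completes that elimination and hydrolyses the O–Si bond to the phenol. The only stereocenter formed, the methoxy carbon of 18, is racemic and is erased on aromatization, so nothing has to be controlled there. The selectivity needed is regiochemical (hydroxyl para, not meta, to C2), secured by the polarity match of diene and alkyne termini. Chemoselectivity among the π bonds follows because the tetrasubstituted, donor-substituted C2=C3 bond and the unactivated vinyl group are not dienophiles for an electron-rich diene. The three methoxymethyl ethers should survive the brief contact with 0.1 M acid at 0 °C.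

Step 11
Reactants: 20 2-(4-hydroxyphenyl)-3,5,7-tris(methoxymethoxy)-8-(2-methylbut-3-en-2-yl)chromen-4-one
Product: 21 3,5,7-trihydroxy-2-(4-hydroxyphenyl)-8-(2-methylbut-3-en-2-yl)chromen-4-one
Conditions: HCl (0.5 M), MeOH, 45 °C
Reagents that add atoms: none
Why: Acid-catalysed acetal exchange with methanol removes the three methoxymethyl groups. The vinyl group could react with 7-OH only after protonation to a secondary cation, which dilute acid at 45 °C should not achieve, so the tert-allyl group is expected to survive.

## Compound list

1 | 2,4,6-trihydroxyacetophenone | CC(=O)c1c(O)cc(O)cc1O | starting material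
2 | 1-bromo-3-methylbut-2-ene | CC(C)=CCBr | starting material
3 | 1-[2,6-dihydroxy-4-(3-methylbut-2-enyloxy)phenyl]ethanone | CC(=O)c1c(O)cc(OCC=C(C)C)cc1O | intermediate
4 | 1-[2-hydroxy-6-(methoxymethoxy)-4-(3-methylbut-2-enyloxy)phenyl]ethanone | CC(=O)c1c(O)cc(OCC=C(C)C)cc1OCOC | intermediate
5 | 1-[2,4-dihydroxy-6-(methoxymethoxy)-3-(2-methylbut-3-en-2-yl)phenyl]ethanone | CC(=O)c1c(O)c(C(C)(C)C=C)c(O)cc1OCOC | intermediate
6 | trimethyl[1-[6-(methoxymethoxy)-3-(2-methylbut-3-en-2-yl)-2,4-bis(trimethylsilyloxy)phenyl]ethenyloxy]silane | C=C(O[Si](C)(C)C)c1c(O[Si](C)(C)C)c(C(C)(C)C=C)c(O[Si](C)(C)C)cc1OCOC | intermediate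
7 | 1-[6-(methoxymethoxy)-3-(2-methylbut-3-en-2-yl)-2,4-bis(trimethylsilyloxy)phenyl]-2-(trimethylsilyloxy)ethanone | C[Si](C)(C)OCC(=O)c1c(O[Si](C)(C)C)c(C(C)(C)C=C)c(O[Si](C)(C)C)cc1OCOC | intermediate
8 | 2-hydroxy-1-[2,4-dihydroxy-6-(methoxymethoxy)-3-(2-methylbut-3-en-2-yl)phenyl]ethanone | OCC(=O)c1c(O)c(C(C)(C)C=C)c(O)cc1OCOC | intermediate
9 | 1-[2-hydroxy-4,6-bis(methoxymethoxy)-3-(2-methylbut-3-en-2-yl)phenyl]-2-(methoxymethoxy)ethanone | COCOCC(=O)c1c(O)c(C(C)(C)C=C)c(OCOC)cc1OCOC | intermediate
10 | 3-(dimethylamino)-1-[2-hydroxy-4,6-bis(methoxymethoxy)-3-(2-methylbut-3-en-2-yl)phenyl]-2-(methoxymethoxy)prop-2-en-1-one (alkene geometry not defined) | CN(C)C=C(OCOC)C(=O)c1c(O)c(C(C)(C)C=C)c(OCOC)cc1OCOC | intermediate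
11 | 3,5,7-tris(methoxymethoxy)-8-(2-methylbut-3-en-2-yl)chromen-4-one | C=CC(C)(C)c1c(OCOC)cc(OCOC)c2c(=O)c(OCOC)coc12 | intermediate
12 | 2-lithio-3,5,7-tris(methoxymethoxy)-8-(2-methylbut-3-en-2-yl)chromen-4-one | C=CC(C)(C)c1c(OCOC)cc(OCOC)c2c(=O)c(OCOC)c([Li])oc12 | intermediate
13 | 2-iodo-3,5,7-tris(methoxymethoxy)-8-(2-methylbut-3-en-2-yl)chromen-4-one | C=CC(C)(C)c1c(OCOC)cc(OCOC)c2c(=O)c(OCOC)c(I)oc12 | intermediate
14 | trimethylsilylacetylene | C#C[Si](C)(C)C | starting material
15 | 3,5,7-tris(methoxymethoxy)-8-(2-methylbut-3-en-2-yl)-2-[(trimethylsilyl)ethynyl]chromen-4-one | C=CC(C)(C)c1c(OCOC)cc(OCOC)c2c(=O)c(OCOC)c(C#C[Si](C)(C)C)oc12 | intermediate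
16 | 2-ethynyl-3,5,7-tris(methoxymethoxy)-8-(2-methylbut-3-en-2-yl)chromen-4-one | C=CC(C)(C)c1c(OCOC)cc(OCOC)c2c(=O)c(OCOC)c(C#C)oc12 | intermediate
17 | (E)-1-methoxy-3-(trimethylsilyloxy)buta-1,3-diene | CO/C=C/C(=C)O[Si](C)(C)C | starting material
18 | 2-[6-methoxy-4-(trimethylsilyloxy)cyclohexa-1,4-dien-1-yl]-3,5,7-tris(methoxymethoxy)-8-(2-methylbut-3-en-2-yl)chromen-4-one (racemic) | C=CC(C)(C)c1c(OCOC)cc(OCOC)c2c(=O)c(OCOC)c(C3=CCC(O[Si](C)(C)C)=CC3OC)oc12 | intermediate
19 | 3,5,7-tris(methoxymethoxy)-8-(2-methylbut-3-en-2-yl)-2-[4-(trimethylsilyloxy)phenyl]chromen-4-one | C=CC(C)(C)c1c(OCOC)cc(OCOC)c2c(=O)c(OCOC)c(-c3ccc(O[Si](C)(C)C)cc3)oc12 | intermediate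
20 | 2-(4-hydroxyphenyl)-3,5,7-tris(methoxymethoxy)-8-(2-methylbut-3-en-2-yl)chromen-4-one | C=CC(C)(C)c1c(OCOC)cc(OCOC)c2c(=O)c(OCOC)c(-c3ccc(O)cc3)oc12 | intermediate
21 | 3,5,7-trihydroxy-2-(4-hydroxyphenyl)-8-(2-methylbut-3-en-2-yl)chromen-4-one | C=CC(C)(C)c1c(O)cc(O)c2c(=O)c(O)c(-c3ccc(O)cc3)oc12 | target

Total step count: 11. Longest linear sequence: 11 steps (1 to 21).

## Least certain steps

**Step 10 (key step).** The alkyne is activated only through the pyranone double bond and is deactivated by three alkoxy donors. Cycloaddition may therefore be slower than thermal decomposition or oligomerization of the diene at 120 °C. A stepwise conjugate addition at the terminal alkyne carbon without ring closure, or partial loss of the 5-O acetal in the acid wash, are further possible failures. Fallback (known chemistry): set out from iodide 13 and introduce ring B whole by Suzuki–Miyaura coupling with 4-hydroxyphenylboronic acid [Pd(PPh3)4, K2CO3, dioxane–water, 80 °C]. This should give 20 directly and rejoins the route at 20.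

**Step 3.** The allyl group may be delivered to the other ortho carbon (C5) if the chelate effect is weak or if the ortho dienones equilibrate by Cope shifts through the acetyl-bearing carbon. The product phenol may also react on at 190 °C, by abnormal Claisen rearrangement or by ring closure of a neighbouring hydroxyl onto the vinyl group. Fallback: remove the regiochemical question by symmetry, setting out from 3.
- Heating 3 (N,N-diethylaniline, 190 °C), whose two ortho carbons are equivalent, should give 1-[2,4,6-trihydroxy-3-(2-methylbut-3-en-2-yl)phenyl]ethanone F1.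
- MOMCl (2.2 equiv) and i-Pr2NEt should protect the 4-OH and the less hindered 6-OH, leaving the hydroxyl between the tert-alkyl and acetyl groups free, to give 1-[2-hydroxy-4,6-bis(methoxymethoxy)-3-(2-methylbut-3-en-2-yl)phenyl]ethanone F2.
- Rubottom oxidation as in step 4 passes through trimethyl[1-[4,6-bis(methoxymethoxy)-3-(2-methylbut-3-en-2-yl)-2-(trimethylsilyloxy)phenyl]ethenyloxy]silane F3 and 1-[4,6-bis(methoxymethoxy)-3-(2-methylbut-3-en-2-yl)-2-(trimethylsilyloxy)phenyl]-2-(trimethylsilyloxy)ethanone F4 to give 2-hydroxy-1-[2-hydroxy-4,6-bis(methoxymethoxy)-3-(2-methylbut-3-en-2-yl)phenyl]ethanone F5.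
- MOMCl and i-Pr2NEt on the primary alcohol of F5 rejoins the route at 9.

**Step 7.** The amide base may add to C2 and open ring C instead of deprotonating, or metalation may be incomplete and leave 11 to be iodinated on ring A. Fallback: avoid C2 metalation, setting out from ketone 9.
- Condensation with N,N-dimethylacetamide dimethyl acetal (PhMe, 100 °C, then AcOH) should give 2-methyl-3,5,7-tris(methoxymethoxy)-8-(2-methylbut-3-en-2-yl)chromen-4-one F6.
- Oxidation of the activated methyl group with SeO2 (dioxane, 90 °C) should give 3,5,7-tris(methoxymethoxy)-8-(2-methylbut-3-en-2-yl)-4-oxochromene-2-carbaldehyde F7.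
- Ohira–Bestmann homologation (dimethyl (1-diazo-2-oxopropyl)phosphonate, K2CO3, MeOH, 0 °C) rejoins the route at 16.

**Step 9.** Once the silyl group is gone, fluoride, acetate or adventitious hydroxide may add to the terminal carbon of the electrophilic alkyne, or the terminal alkyne may oligomerize under base. Fallback: bypass the silyl group, setting out from iodide 13. Stille coupling with tributyl(ethynyl)stannane [Pd(PPh3)4, PhMe, 80 °C] should deliver the terminal alkyne under neutral conditions and rejoins the route at 16.

## Further compounds

F0 | step 10 | none | none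
F1 | step 3 | 1-[2,4,6-trihydroxy-3-(2-methylbut-3-en-2-yl)phenyl]ethanone | CC(=O)c1c(O)cc(O)c(C(C)(C)C=C)c1O
F2 | step 3 | 1-[2-hydroxy-4,6-bis(methoxymethoxy)-3-(2-methylbut-3-en-2-yl)phenyl]ethanone | CC(=O)c1c(O)c(C(C)(C)C=C)c(OCOC)cc1OCOC
F3 | step 3 | trimethyl[1-[4,6-bis(methoxymethoxy)-3-(2-methylbut-3-en-2-yl)-2-(trimethylsilyloxy)phenyl]ethenyloxy]silane | C=C(O[Si](C)(C)C)c1c(O[Si](C)(C)C)c(C(C)(C)C=C)c(OCOC)cc1OCOC
F4 | step 3 | 1-[4,6-bis(methoxymethoxy)-3-(2-methylbut-3-en-2-yl)-2-(trimethylsilyloxy)phenyl]-2-(trimethylsilyloxy)ethanone | C[Si](C)(C)OCC(=O)c1c(O[Si](C)(C)C)c(C(C)(C)C=C)c(OCOC)cc1OCOC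
F5 | step 3 | 2-hydroxy-1-[2-hydroxy-4,6-bis(methoxymethoxy)-3-(2-methylbut-3-en-2-yl)phenyl]ethanone | OCC(=O)c1c(O)c(C(C)(C)C=C)c(OCOC)cc1OCOC
F6 | step 7 | 2-methyl-3,5,7-tris(methoxymethoxy)-8-(2-methylbut-3-en-2-yl)chromen-4-one | C=CC(C)(C)c1c(OCOC)cc(OCOC)c2c(=O)c(OCOC)c(C)oc12
F7 | step 7 | 3,5,7-tris(methoxymethoxy)-8-(2-methylbut-3-en-2-yl)-4-oxochromene-2-carbaldehyde | C=CC(C)(C)c1c(OCOC)cc(OCOC)c2c(=O)c(OCOC)c(C=O)oc12
F0 | step 9 | none | none
A1 | alternative 1 | tert-butyl [2-acetyl-3,5-bis(methoxymethoxy)phenyl] carbonate | CC(=O)c1c(OC(=O)OC(C)(C)C)cc(OCOC)cc1OCOC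
A2 | alternative 1 | 3,5-bis(methoxymethoxy)-6-(propan-2-ylidene)cyclohexa-2,4-dien-1-one | CC(C)=C1C(=O)C=C(OCOC)C=C1OCOC
A3 | alternative 1 | 3,5-bis(methoxymethoxy)-2-(2-methylbut-3-en-2-yl)phenol | C=CC(C)(C)c1c(O)cc(OCOC)cc1OCOC
A4 | alternative 2 | methyl (2E)-5-diazo-3-methoxy-4-oxopent-2-enoate | COC(=O)/C=C(/OC)C(=O)C=[N+]=[N-]
A5 | alternative 2 | [(3,3-dimethylpent-4-en-1-yn-1-yl)oxy]tri(propan-2-yl)silane | C=CC(C)(C)C#CO[Si](C(C)C)(C(C)C)C(C)C
A6 | alternative 2 | methyl 2-hydroxy-6-methoxy-3-(2-methylbut-3-en-2-yl)-4-(triisopropylsilyloxy)benzoate | COC(=O)c1c(OC)cc(O[Si](C(C)C)(C(C)C)C(C)C)c(C(C)(C)C=C)c1O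
A7 | alternative 3 | 2-[1-[4-(methoxymethoxy)phenyl]-2-oxoethoxy]-4,6-bis(methoxymethoxy)-3-(2-methylbut-3-en-2-yl)benzaldehyde (racemic) | C=CC(C)(C)c1c(OCOC)cc(OCOC)c(C=O)c1OC(C=O)c1ccc(OCOC)cc1
A8 | alternative 3 | 5,7-bis(methoxymethoxy)-2-[4-(methoxymethoxy)phenyl]-8-(2-methylbut-3-en-2-yl)chromane-3,4-diol (racemic, one diastereomer drawn) | C=CC(C)(C)c1c(OCOC)cc(OCOC)c2c1O[C@H](c1ccc(OCOC)cc1)[C@@H](O)[C@H]2O
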